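We want the amount of target late in the flask, well after the feed ends at 1.0 h.

| flask | substrate | gas | remark | time |
|---|---|---|---|---|
| winter | 0.10 M (fed, over 1.0 h) | 4.5 mM (held) | the very flask that is asked about, followed so far |  |
| flask | 0.10 M (fed, over 1.0 h) | 4.5 mM (held) |  | 2.0 h |

winter run (percent of the substrate charged)

| time / min | target / % |
|---|---|
| 2.00 | 0.8 |
| 6.00 | 1.1 |
| 10.0 | 1.4 |
| 15.0 | 1.7 |
| 20.0 | 3.5 |
| 30.0 | 5.7 |
| 40.0 | 7.4 |

(each reading ± 0.5 percentage points)

- at the start none of the gas is in solution
- percentages count the whole charge, also what has not yet gone in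

- amount of target in percent of the substrate charged, at 12 min, 40 min, 80 min and 2.0 h

At 40.0 min the winter run, which is this flask followed so far, reads 7.4 % target, with 66.7 % of the charge fed. That makes 0.125 of target per substrate fed and not read as target. We carry this as the standing ratio: target over substrate, counted as fed so far minus target. In the same run it reads 0.117 at 20.0 min and 0.129 at 30.0 min. So it is flat within the scatter, while the substrate fed doubles.

Our bracket is a pair of estimates. The low end holds that ratio with the whole charge in. Target then stands at 11.1 % at 80 min and 2.0 h. The high end keeps the gain of the last 20.0 min, which reads 3.9 percentage points, going at the same pace until 2.0 h. That gives 23.0 %. If the ratio stays flat, target follows the feed, and the feed stops at 1.0 h. So we tighten the bracket to its low end and commit to 11.1 % at both 80 min and 2.0 h.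

The forecast gives 1.5 %, 7.3 %, 15.5 % and 24 %. Its last value stands above our high end. It reads the same stretch differently: “That looks like a ceiling set by gas supply”.

The flask gives 1.78 %, 7.87 %, 13.8 % and 13.3 %.

    substrate + reagent ⇌ target (K = 47.4 M⁻¹, k = 0.137 M⁻¹ s⁻¹)
    substrate → side product (k = 5.56 × 10⁻⁵ s⁻¹)
    gas ⇌ reagent, rate k3*(csat - [reagent]) (kL = 0.00699 s⁻¹)
    target ⇌ isomer of the product (K = 0.365, k = 5.98 × 10⁻⁴ s⁻¹)

At 2.0 h the flask holds 13.3 % target, above our low end and below the high end. The half-life of target passing into its isomer, forward rate alone, is 0.32 h, short against 2.0 h. The standing ratio, counted as before, comes to 0.153 at 2.0 h. Taken with the substrate present in the flask, it reads 0.221 at 2.00 h. At 20.0 h it reads 0.218, with substrate at 3.80 % and target at 0.829 %.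

Readings and results are simulated with constants of no real substance, noise included.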